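**Retrosynthetic overview**
1. Target ⇒ triangelate 11 by a last, catalyst-controlled epoxidation of the prenyl alkene; 11 ⇒ epoxy triol 10 by triple angeloylation.
2. 10 ⇒ α-methylene ketone 9 (oxazaborolidine reduction sets C8); 9 ⇒ ene-diol 8 by hydroxyl-directed epoxidation of the ring alkene.
3. 8 ⇒ iodoallyl ketal 6 by 5-exo vinyl-radical cyclization onto the diene (C1–C7 bond, cis to the C2 oxygen), then ketal hydrolysis; 6 ⇒ diene diol 2 + alkoxyallene 5.
4. Key step: 2 ⇒ toluene by enzymatic dearomative cis-dihydroxylation, which sets C2/C3 in the absolute sense; every other ring stereocentre is relayed from them without protecting groups.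
5. Ring order: the carbocycle is toluene's own ring; a temporary oxolane ketal ring is formed and opened in step 4; then the ring oxirane (step 5); the side-chain oxirane last (step 8).

Assumption: the recombinant toluene-dioxygenase strain E. coli JM109(pDTG601) counts as an available biocatalyst; toluene, methoxyallene, prenyl bromide and angelic acid are bought.

Position labels used below: ring C1 (bears the side chain), C2 and C3 (esters), C4 (methyl, epoxide), C5 (epoxide), C6 (CH2); side chain C7(=C14H2), C8 (ester), C9, C10/C11 (epoxide).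

**Step 1**
Reactants: 1 toluene
Product: 2 (1S,2R)-3-methylcyclohexa-3,5-diene-1,2-diol
Conditions: whole cells of E. coli JM109(pDTG601) expressing toluene dioxygenase, air, glucose feed, phosphate buffer pH 7, 30 °C, toluene supplied as vapour; EtOAc extraction
Reagents that add atoms: dioxygen, O=O
Why: Enzymatic dearomative cis-dihydroxylation, in which the dioxygenase adds both oxygen atoms of O2 to one face across the ortho/meta positions of toluene to give the (1S,2R)-diol, whose two carbinol centres are C3 and C2 of the target in the correct absolute sense.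

**Step 2**
Reactants: 3 methoxyallene; 4 prenyl bromide
Product: 5 3-methoxy-6-methylhepta-1,2,5-triene
Conditions: n-BuLi, THF, −40 °C; then 4, −40 → 0 °C
Reagents that add atoms: none
Why: α-Lithiation of the alkoxyallene next to oxygen followed by SN2 alkylation at the primary allylic carbon of the bromide, with no stereocentre formed.

**Step 3**
Reactants: 2 (1S,2R)-3-methylcyclohexa-3,5-diene-1,2-diol; 5 3-methoxy-6-methylhepta-1,2,5-triene
Product: 6 (1R,6S)-6-[(2-iodo-3-methoxy-6-methylhepta-1,5-dien-3-yl)oxy]-2-methylcyclohexa-2,4-dien-1-ol (both epimers at the ketal carbon)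
Conditions: NIS (1.2 equiv), 5 (1.5 equiv), 4 Å molecular sieves, CH2Cl2, −78 → −30 °C
Reagents that add atoms: N-iodosuccinimide, O=C1CCC(=O)N1I
Why: Iodoalkoxylation of an alkoxyallene (Ueno–Stork-type mixed-ketal formation), in which iodonium adds to the central allene carbon and the oxocarbenium ion is captured by the less hindered hydroxyl distal to the methyl group, leaving both carbinol centres untouched and the ketal carbon as an inconsequential epimer mixture.

**Step 4**
Reactants: 6 (1R,6S)-6-[(2-iodo-3-methoxy-6-methylhepta-1,5-dien-3-yl)oxy]-2-methylcyclohexa-2,4-dien-1-ol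
Product: 8 2-[(1R,5R,6S)-5,6-dihydroxy-4-methylcyclohex-3-en-1-yl]-6-methylhepta-1,5-dien-3-one, via bicyclic methyl ketal 7 (not isolated)
Conditions: Bu3SnH (slow addition), Et3B, air, toluene, 0 °C → rt; then PPTS, acetone/H2O 9:1, rt
Reagents that add atoms: water, O
Why: Ueno–Stork-type 5-exo-trig vinyl-radical cyclization onto the diene terminus, where the oxygen tether forces the new C1–C7 bond onto the face of the C2 oxygen (cis ring fusion sets C1), the allyl radical takes hydrogen at its less hindered secondary end so the trisubstituted alkene stays, and mild acid hydrolysis then opens the ketal to the α-methylene ketone and frees the C2 hydroxyl.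

**Step 5**
Reactants: 8 2-[(1R,5R,6S)-5,6-dihydroxy-4-methylcyclohex-3-en-1-yl]-6-methylhepta-1,5-dien-3-one
Product: 9 2-[(1R,3R,4S,5S,6S)-4,5-dihydroxy-6-methyl-7-oxabicyclo[4.1.0]heptan-3-yl]-6-methylhepta-1,5-dien-3-one
Conditions: VO(acac)2 (5 mol %), t-BuOOH (1.3 equiv, in decane), CH2Cl2, 0 °C
Reagents that add atoms: tert-butyl hydroperoxide, CC(C)(C)OO
Why: Hydroxyl-directed vanadium-catalysed epoxidation, in which the allylic C3 hydroxyl (helped by the cis C2 hydroxyl) delivers the peroxide oxygen to its own face and sets C4 and C5 syn to the diol, while the electron-poor enone alkene and the undirected prenyl alkene do not react.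

**Step 6**
Reactants: 9 2-[(1R,3R,4S,5S,6S)-4,5-dihydroxy-6-methyl-7-oxabicyclo[4.1.0]heptan-3-yl]-6-methylhepta-1,5-dien-3-one
Product: 10 (1S,2S,3S,4R,6R)-4-[(3S)-3-hydroxy-6-methylhepta-1,5-dien-2-yl]-1-methyl-7-oxabicyclo[4.1.0]heptane-2,3-diol
Conditions: (R)-2-methyl-CBS-oxazaborolidine (0.5 equiv), catecholborane (4 equiv, the excess covers the free hydroxyls), toluene, −78 °C; MeOH, then aq. NaHCO3
Reagents that add atoms: none
Why: Corey–Bakshi–Shibata reduction, in which the (R)-oxazaborolidine treats the α-branched alkenyl group as the large and the CH2 group as the small ketone substituent and delivers hydride 1,2 to give the (8S)-allylic alcohol under catalyst control, the epoxide being inert at −78 °C.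

**Step 7**
Reactants: 10 (1S,2S,3S,4R,6R)-4-[(3S)-3-hydroxy-6-methylhepta-1,5-dien-2-yl]-1-methyl-7-oxabicyclo[4.1.0]heptane-2,3-diol
Product: 11 (1R,2S,3S,4R,6R)-1-methyl-4-[(3S)-6-methyl-3-{[(2Z)-2-methylbut-2-enoyl]oxy}hepta-1,5-dien-2-yl]-7-oxabicyclo[4.1.0]heptane-2,3-diyl bis[(2Z)-2-methylbut-2-enoate]
Conditions: angelic acid (6 equiv), 2,4,6-trichlorobenzoyl chloride (6 equiv), Et3N (excess), toluene, rt, precipitated salt filtered off; then 10, toluene, 75 °C
Reagents that add atoms: angelic acid ((2Z)-2-methylbut-2-enoic acid), OC(=O)/C(C)=C\C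
Why: Yamaguchi-type mixed-anhydride esterification, in which the di-ortho-substituted aroyl carbonyl is shielded so each hydroxyl attacks the angeloyl carbonyl, and leaving out nucleophilic acyl-transfer catalysts keeps the Z geometry; no stereocentre is touched.

**Step 8**
Reactants: 11 (1R,2S,3S,4R,6R)-1-methyl-4-[(3S)-6-methyl-3-{[(2Z)-2-methylbut-2-enoyl]oxy}hepta-1,5-dien-2-yl]-7-oxabicyclo[4.1.0]heptane-2,3-diyl bis[(2Z)-2-methylbut-2-enoate]
Product: 12 (1R,2S,3S,4R,6R)-4-[(3S)-4-[(2R)-3,3-dimethyloxiran-2-yl]-3-{[(2Z)-2-methylbut-2-enoyl]oxy}but-1-en-2-yl]-1-methyl-7-oxabicyclo[4.1.0]heptane-2,3-diyl bis[(2Z)-2-methylbut-2-enoate] (target)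
Conditions: 1,2:4,5-di-O-isopropylidene-β-D-erythro-2,3-hexodiulo-2,6-pyranose (D-fructose-derived Shi ketone, 0.3 equiv), KHSO5 (as 2KHSO5·KHSO4·K2SO4, 1.4 equiv), K2CO3, Bu4NHSO4, MeCN/dimethoxymethane, aq. Na2B4O7 buffer pH 10.5, 0 °C
Reagents that add atoms: potassium peroxymonosulfate, [K+].[O-]S(=O)(=O)OO
Why: Shi asymmetric epoxidation, in which the chiral dioxirane attacks the only electron-rich trisubstituted alkene through the spiro transition state to give the (10R)-epoxide under catalyst control, the conjugated angelate alkenes and the 1,1-disubstituted allylic-ester alkene being too electron-poor to compete.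

**Compound list**
1 | toluene | Cc1ccccc1 | starting material
2 | (1S,2R)-3-methylcyclohexa-3,5-diene-1,2-diol | CC1=CC=C[C@H](O)[C@@H]1O | intermediate
3 | methoxyallene (1-methoxypropa-1,2-diene) | COC=C=C | starting material
4 | prenyl bromide (1-bromo-3-methylbut-2-ene) | CC(C)=CCBr | starting material
5 | 3-methoxy-6-methylhepta-1,2,5-triene | C=C=C(OC)CC=C(C)C | intermediate
6 | (1R,6S)-6-[(2-iodo-3-methoxy-6-methylhepta-1,5-dien-3-yl)oxy]-2-methylcyclohexa-2,4-dien-1-ol, ketal epimers | CC1=CC=C[C@H](OC(OC)(CC=C(C)C)C(I)=C)[C@@H]1O | intermediate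
7 | (3aR,7R,7aS)-2-methoxy-6-methyl-3-methylidene-2-(3-methylbut-2-en-1-yl)-2,3,3a,4,7,7a-hexahydro-1-benzofuran-7-ol, ketal epimers | C=C1[C@H]2CC=C(C)[C@@H](O)[C@H]2OC1(OC)CC=C(C)C | intermediate (not isolated)
8 | 2-[(1R,5R,6S)-5,6-dihydroxy-4-methylcyclohex-3-en-1-yl]-6-methylhepta-1,5-dien-3-one | C=C([C@H]1CC=C(C)[C@@H](O)[C@H]1O)C(=O)CC=C(C)C | intermediate
9 | 2-[(1R,3R,4S,5S,6S)-4,5-dihydroxy-6-methyl-7-oxabicyclo[4.1.0]heptan-3-yl]-6-methylhepta-1,5-dien-3-one | C=C([C@H]1C[C@H]2O[C@@]2(C)[C@@H](O)[C@H]1O)C(=O)CC=C(C)C | intermediate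
10 | (1S,2S,3S,4R,6R)-4-[(3S)-3-hydroxy-6-methylhepta-1,5-dien-2-yl]-1-methyl-7-oxabicyclo[4.1.0]heptane-2,3-diol | C=C([C@@H](O)CC=C(C)C)[C@H]1C[C@H]2O[C@@]2(C)[C@@H](O)[C@H]1O | intermediate
11 | (1R,2S,3S,4R,6R)-1-methyl-4-[(3S)-6-methyl-3-{[(2Z)-2-methylbut-2-enoyl]oxy}hepta-1,5-dien-2-yl]-7-oxabicyclo[4.1.0]heptane-2,3-diyl bis[(2Z)-2-methylbut-2-enoate] | C=C([C@H](CC=C(C)C)OC(=O)/C(C)=C\C)[C@H]1C[C@H]2O[C@@]2(C)[C@@H](OC(=O)/C(C)=C\C)[C@H]1OC(=O)/C(C)=C\C | intermediate
12 | (1R,2S,3S,4R,6R)-4-[(3S)-4-[(2R)-3,3-dimethyloxiran-2-yl]-3-{[(2Z)-2-methylbut-2-enoyl]oxy}but-1-en-2-yl]-1-methyl-7-oxabicyclo[4.1.0]heptane-2,3-diyl bis[(2Z)-2-methylbut-2-enoate] | C=C([C@H](C[C@H]1OC1(C)C)OC(=O)/C(C)=C\C)[C@H]1C[C@H]2O[C@@]2(C)[C@@H](OC(=O)/C(C)=C\C)[C@H]1OC(=O)/C(C)=C\C | target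

**Step count**
Total: 8 steps. Longest linear sequence: 7 steps (1, 3, 4, 5, 6, 7, 8, from toluene); step 2 is a one-step side branch.

**Three steps most likely to fail**

Step 3 (iodoketalization). The risks are acylation-type selectivity between the two hydroxyls, formation of a fully substituted ketal, and the sensitivity of the diene diol to electrophiles and acid. The fallback sets out from 2 and returns at 8. The distal hydroxyl is silylated with (1-bromovinyl)chlorodimethylsilane (Et3N, CH2Cl2, −78 °C), a reaction class with established distal selectivity on such diols, to give the bromovinylsilyl ether F1. The same Bu3SnH/Et3B 5-exo vinyl-radical cyclization gives the cis-fused cyclic alkenylsiloxane F2. Tamao oxidation (H2O2, KF, KHCO3, THF/MeOH) converts the vinyl–silicon bond into a carbonyl and gives the methyl ketone F3. Condensation with 2,4,6-triisopropylbenzenesulfonohydrazide gives the trisylhydrazone F4. Shapiro reaction (n-BuLi, THF, −78 → 0 °C) gives the vinyllithium F5, which is acylated in the same flask with N-methoxy-N,4-dimethylpent-3-enamide to give 8.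

Step 6 (oxazaborolidine reduction). The two free ring hydroxyls (and a possible cyclic hemiketal form of the γ-hydroxy ketone) may slow the catalyst or lower the selectivity. The fallback sets out from 9 and returns at 11, bypassing 10. The two ring hydroxyls are angeloylated first with the same mixed anhydride to give the bis-angelate enone F6. The reduction is then run on this hydroxyl-free ketone to give the (8S)-allylic alcohol F7. The remaining hydroxyl is angeloylated to give 11.

Step 7 (triple angeloylation). The risks are incomplete acylation of the hindered C3 hydroxyl, Z to E drift at 75 °C, and epoxide opening. The fallback sets out from 10 and returns at 11. All three hydroxyls are esterified with 2-[bis(2,2,2-trifluoroethoxy)phosphoryl]propanoic acid (DCC, DMAP, CH2Cl2, 0 °C) to give the tris-phosphonate F8. The three Z-alkenes are then built on the molecule by threefold Still–Gennari olefination with acetaldehyde (KN(SiMe3)2, 18-crown-6, THF, −78 °C), which gives 11.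

**Further compounds**
F1 | step 3 | (1R,6S)-6-{[(1-bromoethenyl)dimethylsilyl]oxy}-2-methylcyclohexa-2,4-dien-1-ol | CC1=CC=C[C@H](O[Si](C)(C)C(Br)=C)[C@@H]1O
F2 | step 3 | (3aS,7R,7aS)-2,2,6-trimethyl-3-methylidene-2,3,3a,4,7,7a-hexahydro-1,2-benzoxasilol-7-ol | C=C1[C@H]2CC=C(C)[C@@H](O)[C@H]2O[Si]1(C)C
F3 | step 3 | 1-[(1S,5R,6S)-5,6-dihydroxy-4-methylcyclohex-3-en-1-yl]ethan-1-one | CC(=O)[C@H]1CC=C(C)[C@@H](O)[C@H]1O
F4 | step 3 | N'-{1-[(1R,5R,6S)-5,6-dihydroxy-4-methylcyclohex-3-en-1-yl]ethylidene}-2,4,6-tri(propan-2-yl)benzenesulfonohydrazide | CC(=NNS(=O)(=O)c1c(C(C)C)cc(C(C)C)cc1C(C)C)[C@H]1CC=C(C)[C@@H](O)[C@H]1O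
F5 | step 3 | {1-[(1R,5R,6S)-5,6-bis(lithiooxy)-4-methylcyclohex-3-en-1-yl]ethenyl}lithium | [Li]C(=C)[C@H]1CC=C(C)[C@@H](O[Li])[C@H]1O[Li]
F6 | step 6 | (1R,2S,3S,4R,6R)-1-methyl-4-(6-methyl-3-oxohepta-1,5-dien-2-yl)-7-oxabicyclo[4.1.0]heptane-2,3-diyl bis[(2Z)-2-methylbut-2-enoate] | C=C([C@H]1C[C@H]2O[C@@]2(C)[C@@H](OC(=O)/C(C)=C\C)[C@H]1OC(=O)/C(C)=C\C)C(=O)CC=C(C)C
F7 | step 6 | (1R,2S,3S,4R,6R)-4-[(3S)-3-hydroxy-6-methylhepta-1,5-dien-2-yl]-1-methyl-7-oxabicyclo[4.1.0]heptane-2,3-diyl bis[(2Z)-2-methylbut-2-enoate] | C=C([C@@H](O)CC=C(C)C)[C@H]1C[C@H]2O[C@@]2(C)[C@@H](OC(=O)/C(C)=C\C)[C@H]1OC(=O)/C(C)=C\C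
F8 | step 7 | (1R,2S,3S,4R,6R)-4-[(3S)-3-({2-[bis(2,2,2-trifluoroethoxy)phosphoryl]propanoyl}oxy)-6-methylhepta-1,5-dien-2-yl]-1-methyl-7-oxabicyclo[4.1.0]heptane-2,3-diyl bis{2-[bis(2,2,2-trifluoroethoxy)phosphoryl]propanoate}, epimers at the phosphonate-bearing carbons | C=C([C@H](CC=C(C)C)OC(=O)C(C)P(=O)(OCC(F)(F)F)OCC(F)(F)F)[C@H]1C[C@H]2O[C@@]2(C)[C@@H](OC(=O)C(C)P(=O)(OCC(F)(F)F)OCC(F)(F)F)[C@H]1OC(=O)C(C)P(=O)(OCC(F)(F)F)OCC(F)(F)F
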